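Readings and results come from a simulation from invented constants; noise was put on by code.

- In time, my ladder comes from the north-west run, whose charges match maple and cedar except for partner. Its first reading gives a first-order time constant of 1.72 min for left-handed substrate and 4.66 min for right-handed substrate. The left-handed logarithm of that run, however, reads as nearing its last value with a time constant τ of 0.633 min, so the north-west reaction fades sooner than either substrate is used up, and its last reading stands at partial conversion.

| setting | north | north-west | south-west | maple | cedar |
|---|---|---|---|---|---|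
| left-handed substrate | 5.0 × 10⁻⁴ M | 5.0 × 10⁻⁴ M | 0.0010 M | 5.0 × 10⁻⁴ M | 5.0 × 10⁻⁴ M |
| right-handed substrate | 5.0 × 10⁻⁴ M | 5.0 × 10⁻⁴ M | 0.0010 M | 5.0 × 10⁻⁴ M | 5.0 × 10⁻⁴ M |
| partner | 0.75 equiv | 1.1 equiv | 1.5 equiv | 1.50 equiv | 1.50 equiv |
| precatalyst | 1 mol% | 1 mol% | 1 mol% | 1 mol% | 1 mol% |
| added ligand | 17 µM | 17 µM | 17 µM | 17 µM | 17 µM |
| impurity | 5.9 µM | 5.9 µM | 5.9 µM | 5.9 µM | 5.9 µM |
| remark | run made earlier | run made earlier | run made earlier |  |  |
| time |  |  |  | 2.5 min | 1.5 min |

| run | time / min | left-handed product / % | right-handed product / % |
|---|---|---|---|
| north | 0.500 | 8.5 | 3.1 |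
| north | 1.00 | 12.3 | 3.8 |
| north | 1.50 | 13.1 | 4.7 |
| north | 2.00 | 14.2 | 5.1 |
| north | 2.50 | 14.5 | 4.9 |
| north-west | 0.200 | 5.5 | 2.1 |
| north-west | 0.667 | 14.0 | 4.6 |
| north-west | 1.33 | 16.9 | 7.1 |
| north-west | 2.00 | 18.2 | 7.4 |
| north-west | 2.50 | 19.8 | 7.0 |
| south-west | 0.200 | 20.4 | 8.0 |
| south-west | 0.667 | 34.7 | 17.5 |
| south-west | 1.33 | 41.0 | 21.9 |
| south-west | 2.00 | 43.0 | 24.6 |
| south-west | 2.50 | 44.0 | 25.0 |

(scatter of a reading: 0.5 percentage points)

- free catalyst is single-handed; left-handed substrate and right-handed substrate are mirror images of each other, charged as a racemate, each of them at the stated concentration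
- an excess is the difference of the two amounts in percent of their sum
- an excess is below zero if the other one leads

- which of the two ends with the higher excess of left-handed product over right-handed product in the product ("neither" if they lie within 2 percentage points) (maple / cedar / neither)
- excess of left-handed product over right-handed product in the product at the end, maple
- excess of left-handed product over right-handed product in the product at the end, cedar

- I work in logarithms: doubling a product percentage gives the share of that substrate's own charge that has become product, and the exposure x is minus the logarithm of the fraction of right-handed substrate left.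
- I carry s = 3.34 from the last north-west reading, the selectivity factor, which is the logarithm of the fraction of left-handed substrate left over that of the right-handed; north reads 3.32 and south-west 3.06.
- Exposure goes up 1.46-fold from north to north-west while partner goes up 1.47-fold, so I scale it to 0.206 for maple.
- By τ I estimate that cedar reaches 92.4 % of that exposure, so with converted shares of 1−exp(−sx) and 1−exp(−x) I reckon 45.6 % for maple and 46.2 % for cedar, a gap of 0.60 percentage points against a margin of 2 points.
- The forecast says neither, with 43.5 % for maple and 44.5 % for cedar, on the ground that “Maple and cedar differ only in stopping time”; my maple figure stands 2.1 points above its figure.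
- The flask gives neither, with 42.2 % for maple and 43.0 % for cedar.

    free catalyst + left-handed substrate ⇌ catalyst intermediate A (K = 1700 /M, k = 1.90 × 10⁵ /M/s)
    free catalyst + right-handed substrate ⇌ catalyst intermediate B (K = 1800 /M, k = 87000 /M/s)
    partner + catalyst intermediate A → free catalyst + left-handed product (k = 58000 /M/s)
    partner + catalyst intermediate B → free catalyst + right-handed product (k = 17000 /M/s)
    precatalyst → free catalyst (k = 0.300 /s)
    free catalyst + added ligand ⇌ idle complex, settled at all times (K = 5.50 × 10⁵ /M)
    free catalyst + impurity → spent catalyst (k = 1.10 × 10⁵ /M/s)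

- In maple's unbound remainders, 53 % of left-handed and 81 % of right-handed substrate, the ratio of logarithms s comes to 3.01. A neighbour of cedar with 2.4 × 10⁻⁶ M of impurity reaches exposure 0.337, where s of 3.34 gives an excess of 40.5 % and that flask ends with 38.1 %. Maple has not come to rest at 2.50 min, with 94.7 % of the catalyst spent; by 25.0 min that is >99.9 %, left-handed product climbs from 23.3 % to 25.3 %, right-handed product from 9.49 % to 10.5 %, and the excess moves from 42.2 % to 41.3 %.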